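**Retrosynthetic overview**

1. Target ⇒ ring-B ketone (the 4,5-dione): the C4 carbinol is put in last by a 1,2-reduction that C2 steers cis. Keeping C4 at the ketone level until then makes C3 an enolisable carbon nucleophile.
2. Dione ⇒ C2–C3 disconnection in ring B: acid-catalysed cycloisomerisation of the 1-alkenyl enol ether of 2-acetylcyclohexane-1,3-dione (O1–C2H=CH–C16H33), run with a chiral Brønsted acid so that C2 is set as the bond forms.
3. Enabling feature: the C4a=C8a double bond of carbocyclic ring A holds the ether oxygen O1 (on C8a) and the acetyl group C4(=O)–C3H3 (on C4a) cis and coplanar. Protonation of the enol ether turns C2 into an O1-bound oxocarbenium ion that the enol carbon C3 reaches through a six-membered array, so forming C2–C3 closes ring B (O1, C2, C3, C4, C4a, C8a).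
4. Alkenyl ether ⇒ O1–C2 disconnection: O-alkylation of the triketone with the α-chloro sulfide of octadecanal, then oxidation and sulfoxide elimination.
5. Order of rings: ring A is bought with the triketone; ring B is closed in step 5 (C2, catalyst control); step 6 sets C4 (substrate control).

Key step: step 5

Assumption: the triketone is taken to be alkylated on a ring enol oxygen (not the acetyl oxygen), and the sense of induction of the chiral acid is not safely predictable, so the antipode that gives 2S is to be fixed in the first runs (both antipodes derive from commercial BINOL).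

**Route**

Step 1
Reactants: 1 octadecanal
Product: 2 rac-[(1-chlorooctadecyl)sulfanyl]benzene
Conditions: PhSH (1.0 equiv), dry HCl gas, anhydrous CaCl2, CH2Cl2, −20 °C → 0 °C; used crude
Reagents that add atoms: thiophenol, Sc1ccccc1; hydrogen chloride, Cl
Why: Hemithioacetal formation followed by hydroxyl-for-chloride exchange through the sulfur-stabilised thionium ion (α-chloro sulfide synthesis from aldehyde, thiol and HCl) brings the aldehyde carbon, the future C2, to the acetal level with one good leaving group; no stereocentre needs control (racemate).

Step 2
Reactants: 3 2-acetylcyclohexane-1,3-dione; 2 rac-[(1-chlorooctadecyl)sulfanyl]benzene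
Product: 4 rac-2-acetyl-3-{[1-(phenylsulfanyl)octadecyl]oxy}cyclohex-2-en-1-one
Conditions: Cs2CO3 (1.0 equiv), MeCN, 0 °C; then crude 2 in CH2Cl2, −20 °C → rt
Reagents that add atoms: none
Why: O-alkylation of a β-tricarbonyl enolate by an ionising α-chloro sulfide (substitution via the thionium ion, as with chloromethyl ethers and sulfides on enolised 1,3-diones) should form the O1–C2 bond at the ring oxygen, because the central carbon is fully substituted and the weakly basic caesium enolate limits dehydrochlorination of 2; the acetal centre forms as a racemate and is erased in step 4.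

Step 3
Reactants: 4 rac-2-acetyl-3-{[1-(phenylsulfanyl)octadecyl]oxy}cyclohex-2-en-1-one
Product: 5 2-acetyl-3-{[1-(phenylsulfinyl)octadecyl]oxy}cyclohex-2-en-1-one (mixture of diastereomers)
Conditions: mCPBA (1.0 equiv), CH2Cl2, −78 °C → −30 °C; cold aqueous NaHCO3 work-up; used crude
Reagents that add atoms: mCPBA, OOC(=O)c1cccc(Cl)c1
Why: Sulfide-to-sulfoxide oxidation with one equivalent of peracid at low temperature should be chemoselective because the sulfide is by far the most nucleophilic site (the push–pull ring alkene is electron-poor); the configurations at sulfur and at the acetal carbon are irrelevant.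

Step 4
Reactants: 5 2-acetyl-3-{[1-(phenylsulfinyl)octadecyl]oxy}cyclohex-2-en-1-one
Product: 6 2-acetyl-3-{[(1E)-octadec-1-en-1-yl]oxy}cyclohex-2-en-1-one (mainly E expected; the Z isomer is equally usable)
Conditions: PhMe, 4 Å MS, 80 °C, dilute, Ar; rapid filtration through deactivated silica
Reagents that add atoms: none
Why: Thermal syn-elimination of benzenesulfenic acid (sulfoxide pyrolysis), helped by the α-oxygen, can only take a hydrogen from the side-chain methylene and should therefore give the 1-alkenyl ether regiospecifically; alkene geometry does not matter because this double bond is protonated in step 5.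

Step 5
Reactants: 6 2-acetyl-3-{[(1E)-octadec-1-en-1-yl]oxy}cyclohex-2-en-1-one
Product: 7 (2S)-2-heptadecyl-2,3,7,8-tetrahydro-4H-chromene-4,5(6H)-dione
Conditions: BINOL-derived imidodiphosphorimidate Brønsted acid (IDPi, N-triflyl, 3,3'-diaryl; 3 mol%, antipode giving 2S), CH2Cl2/PhMe, 4 Å MS, −40 °C, high dilution; 2,6-lutidine quench, cold filtration through a short silica pad; crude 7 used at once
Reagents that add atoms: none
Why: Proposed new method: the confined chiral acid protonates the side-chain CH of the enol ether of 6 to give an O1-bound oxocarbenium ion at C2 held as a contact ion pair, the acetyl group on C4a enolises under the same acid, and its terminal carbon C3 attacks C2 before the proton returns to the catalyst, so 6 isomerises to 7 with no by-product. The closest known reaction types are the Petasis–Ferrier rearrangement, in which an oxocarbenium ion and an enol(ate) recombine to form this same C2–C3 bond of a pyran-4-one, and chiral Brønsted acid catalysis of enol additions to oxocarbenium ions generated from vinyl ethers or acetals (counteranion-directed catalysis). Ring B closes in the 6-(enolendo)-endo-trig mode. C2 is the only new stereocentre and is set by the chiral anion, which shields one face of the planar oxocarbenium ion while hydrogen-bonding the enol. The step needs C–C closure rather than loss of the oxygen substituent: the C4a=C8a bond of ring A fixes O1 and the acetyl group cis and coplanar so that C3 reaches C2 through a six-membered array, displacement of O1 itself by C3 would be an impossible endocyclic substitution, and capture of the cation by the acetyl oxygen is reversible and non-productive. Molecular sieves exclude water, whose cleavage of the enol ether would open a racemic intermolecular pathway, and low temperature with dilution limits cationic oligomerisation and acid-mediated ring opening of 7.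

Step 6
Reactants: 7 (2S)-2-heptadecyl-2,3,7,8-tetrahydro-4H-chromene-4,5(6H)-dione
Product: 8 (2S,4R)-2-heptadecyl-4-hydroxy-2,3,4,6,7,8-hexahydro-5H-chromen-5-one
Conditions: NaBH4 (1.0 equiv), CeCl3·7H2O (1.1 equiv), MeOH/CH2Cl2, −78 °C; neutral aqueous NH4Cl quench; Et3N-deactivated silica (8 is acid-sensitive at C4)
Reagents that add atoms: none
Why: In this Luche reduction the cerium-modified borohydride should add 1,2 to the ring-B carbonyl C4 in preference to C5 (the α-methylene of C4 carries the β-oxygen O1, as in the more electrophilic tetrahydropyran-4-ones, whereas C5 is an ordinary 3-alkoxycyclohexenone carbonyl) by axial attack on the half-chair with the C2 heptadecyl group pseudo-equatorial, so the new hydroxyl should come out pseudo-equatorial and cis to the side chain (4R, set by C2), while the low temperature keeps the base-sensitive C2 centre of 7 from racemising by retro-oxa-Michael ring opening.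

**Compound list**

1 | octadecanal | CCCCCCCCCCCCCCCCCC=O | starting material
2 | rac-[(1-chlorooctadecyl)sulfanyl]benzene | CCCCCCCCCCCCCCCCCC(Cl)Sc1ccccc1 | intermediate
3 | 2-acetylcyclohexane-1,3-dione (drawn as its ring enol) | CC(=O)C1=C(O)CCCC1=O | starting material
4 | rac-2-acetyl-3-{[1-(phenylsulfanyl)octadecyl]oxy}cyclohex-2-en-1-one | CCCCCCCCCCCCCCCCCC(Sc1ccccc1)OC1=C(C(C)=O)C(=O)CCC1 | intermediate
5 | 2-acetyl-3-{[1-(phenylsulfinyl)octadecyl]oxy}cyclohex-2-en-1-one (diastereomer mixture) | CCCCCCCCCCCCCCCCCC(OC1=C(C(C)=O)C(=O)CCC1)S(=O)c1ccccc1 | intermediate
6 | 2-acetyl-3-{[(1E)-octadec-1-en-1-yl]oxy}cyclohex-2-en-1-one | CCCCCCCCCCCCCCCC/C=C/OC1=C(C(C)=O)C(=O)CCC1 | intermediate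
7 | (2S)-2-heptadecyl-2,3,7,8-tetrahydro-4H-chromene-4,5(6H)-dione | CCCCCCCCCCCCCCCCC[C@H]1CC(=O)C2=C(CCCC2=O)O1 | intermediate
8 | (2S,4R)-2-heptadecyl-4-hydroxy-2,3,4,6,7,8-hexahydro-5H-chromen-5-one | CCCCCCCCCCCCCCCCC[C@H]1C[C@@H](O)C2=C(CCCC2=O)O1 | target

**Step count and risks**

Total step count: 6. Longest linear sequence: 6 steps (1 → 2 → 4 → 5 → 6 → 7 → 8).

Steps most likely to fail:

1. Step 5 (Proposed new method). What may go wrong: C-protonation of the acyl-type enol ether may be too slow for turnover; cationic oligomerisation of the enol ether may outrun ring closure; hydrolytic cleavage followed by intermolecular condensation would give racemic material; enantiopurity may erode through acid-mediated ring opening and reclosure at C2. Fallback with known chemistry, setting out from 3 and returning at 7: the C2–C3 bond would be made intermolecularly by a boron aldol and ring B closed through oxygen. 3 would be O-methylated (trimethylsilyldiazomethane, MeOH/PhMe, 0 °C) to 2-acetyl-3-methoxycyclohex-2-en-1-one F1. Its boron enolate (Ipc2BCl of the antipode that gives the 3S carbinol, Et3N, Et2O, −78 °C) would be added to octadecanal 1 to give 2-[(3S)-3-hydroxyicosanoyl]-3-methoxycyclohex-2-en-1-one F2. PPTS in CH2Cl2 should then close ring B by addition–elimination of the C2 hydroxyl at C8a with loss of methanol, giving 7.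

2. Step 6. What may go wrong: competing hydride attack at the C5 carbonyl (regioselectivity between the two vinylogous-ester carbonyls is argued from inductive activation only) and base-induced ring opening at C2 before reduction. Fallback setting out from 3 and returning at 8: the C4 carbonyl would be reduced before ring B exists, under hydroxyl direction. The aldol 2-[(3S)-3-hydroxyicosanoyl]-3-methoxycyclohex-2-en-1-one F2, made from 3 through 2-acetyl-3-methoxycyclohex-2-en-1-one F1 as above, would be treated with Me4NBH(OAc)3 in MeCN/AcOH at −30 °C (Evans–Saksena reduction). The C2 hydroxyl binds the borohydride and delivers hydride only to the neighbouring C4 carbonyl, 1,3-anti, which should give 2-[(1R,3S)-1,3-dihydroxyicosyl]-3-methoxycyclohex-2-en-1-one F3. PPTS (CH2Cl2, 0 °C) should then cyclise F3 with loss of methanol to 8; the 1,3-anti diol maps onto the 2,4-cis ring.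

3. Step 2. What may go wrong: dehydrochlorination of 2 to the vinyl sulfide may outrun substitution, and alkylation may occur at the acetyl oxygen instead of the ring oxygen. Fallback setting out from 3 and returning at 6: the enol oxygen would be alkenylated directly by an oxidative copper-mediated coupling of Chan–Lam type with [(1E)-octadec-1-en-1-yl]boronic acid F4 (from 1-octadecyne by hydroboration with catecholborane and hydrolysis), using Cu(OAc)2, pyridine, 4 Å MS, air, CH2Cl2, rt. This should give 6 in one operation and makes 2, 4 and 5 unnecessary.

**Further compounds**

F1 | step 5 | 2-acetyl-3-methoxycyclohex-2-en-1-one | COC1=C(C(C)=O)C(=O)CCC1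
F2 | step 5 | 2-[(3S)-3-hydroxyicosanoyl]-3-methoxycyclohex-2-en-1-one | CCCCCCCCCCCCCCCCC[C@H](O)CC(=O)C1=C(OC)CCCC1=O
F3 | step 6 | 2-[(1R,3S)-1,3-dihydroxyicosyl]-3-methoxycyclohex-2-en-1-one | CCCCCCCCCCCCCCCCC[C@H](O)C[C@@H](O)C1=C(OC)CCCC1=O
F4 | step 2 | [(1E)-octadec-1-en-1-yl]boronic acid | CCCCCCCCCCCCCCCC/C=C/B(O)O
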